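## Structural features

1. The target is a flavonol, 3,5-dihydroxy-2-(2,5-dihydroxyphenyl)-6,7,8-trimethoxy-4H-chromen-4-one. Benzo ring A (C4a, C5, C6, C7, C8, C8a) is fused along C4a–C8a to pyranone ring C (O1, C2, C3, C4), and ring C carries ring B through the C2–C1' bond.
2. Ring A has no hydrogen: C5 bears OH, C6, C7 and C8 bear OMe, C8a bears O1 and C4a bears the C4 carbonyl carbon, so five of its six substituents are oxygen.
3. There is no stereocentre and no stable axis, so every selectivity question is one of position or of chemoselectivity among seven oxygen functions.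
4. Three parts are fragile: ring B, a hydroquinone that air and base turn into a quinone; the C3–OH/C4=O diosphenol of ring C, which chelates metals and is oxidised in alkali; and the three methyl ethers, which must outlast the release of four hydroxyl groups.
5. The real difficulty is ring A: a contiguous pentaoxygenated, hexasubstituted benzene cannot be finished by late substitution, its usual acetophenone precursors are multistep targets themselves, and O5 must end free while O6, O7 and O8 are methylated.
6. The key step exploits two features: C5–C6–C7–C8 is a chain of four oxygen-bearing carbons, with two methyl enol ether carbons (C6, C7) between two carbons at the carbonyl level (C5, C8), which is the carbon ring of a squaric ester cut open between C5 and C8; and C4a=C8a, with O1 on one end and C4=O on the other, is the free C5=C6 double bond of a monocyclic 2-aryl-3-oxy-4-pyranone that already holds rings B and C.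
7. The C8a end of that double bond has O1 as its second neighbour, so an annulation that starts at C8a can close at C4a only, and the mechanism tells the two ends C5 and C8 of the four-carbon unit apart.
8. Apart from the roles of O1 and O5, ring A is symmetric about the C7–C4a axis, so an acid-induced opening and reclosure of ring C would be degenerate.

## Logic of the disconnections

**17 from 16.**
- Bonds cut: the three O–CH2 acetal bonds at O3, O2' and O5'.
- Reason: the hydroquinone of ring B and the enol at C3 cannot face strong base, silver oxide and 138 °C unmasked. One kind of acetal on all three lets a single mild acid step end the route.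
- Gain: small in skeleton, large in safety. O5 needs no group, because it is born free and is tied to C4=O by a hydrogen bond.
- Demand: the cleavage must spare three aryl methyl ethers and exclude oxygen.

**16 from 13 (key disconnection).**
- Bonds cut: C4a–C5 of ring A. In the same retrosynthetic move C5 and C8 are joined again, so that C5–C6–C7–C8 folds back into a four-membered ring hanging on C8a of a monocyclic ring C.
- Reason: this is the only cut that removes the hexasubstituted benzene altogether instead of passing it on to a precursor.
- Gain: a pentaoxygenated arene fused to a heterocycle becomes two simple rings joined by one single bond. O5 (former ring carbonyl oxygen, ends as free OH) and O8 (ether oxygen) are told apart by the mechanism.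
- Demand: on heating, the four-membered ring must open with ring C turned inward, and the ketene so formed must close on C4a faster than it is lost in other ways.
- In one sentence: ring A is made last, by thermal electrocyclic ring expansion of 13, which already holds finished rings B and C. That sentence does not fit a chalcone or diketone route.

**13 from 12.**
- Bond cut: O8–CH3.
- Reason: the oxygen on the quaternary carbon must be an ether before the ring expansion, otherwise ring A would appear as an air-sensitive 5,8-hydroquinone with two free hydroxyls.
- Gain: the O5/O8 problem is solved on an aliphatic alcohol, where no second hydroxyl competes.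
- Demand: alkylation of a hindered tertiary carbinol without a free alkoxide and without attack on the ring C carbonyl oxygen.

**12 from 8 and 9.**
- Bond cut: C8–C8a.
- Reason: C8a is an sp2 carbon next to O1 and can carry a negative charge, and C8 is a carbonyl carbon of 9.
- Gain: the route becomes convergent. 9 brings C5–C8 with O6 and O7 already methylated, and its two carbonyl groups are equivalent, so only one monoadduct exists.
- Demand: site-selective metalation of 8 at the C–H next to O1, and one clean 1,2-addition.

**8 from 3 and 5.**
- Bond cut: C2–C1'.
- Reason: this is the only bond between rings B and C. Placing ring B first blocks C2, which leaves a single position next to O1 for the later metalation.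
- Gain: two small monocyclic partners.
- Demand: a cross-coupling between two carbons that each carry an ortho oxygen, with an organometal soft enough to leave C4=O alone.

**3 from 1 through 2.**
- Bonds cut: the O3–CH2 acetal bond and the C2–Br bond.
- Reason: the enol at C3 makes C2 the natural site of electrophilic halogenation.
- Gain: a commercial heterocycle supplies all of ring C with O3 in place.
- Demand: monohalogenation at C2 only.

**5 from 4.**
- Bonds cut: the two O–CH2 acetal bonds of ring B.
- Reason: the acetal oxygens direct the metalation that activates C1', and all four ring hydrogens are equivalent.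
- Gain: a commodity starting material.
- Demand: none beyond complete double alkylation.

## Other disconnections considered

**Alternative 1:** This is the cut that comes to mind first.
- Cut: O1–C2 and the C3–O bond are cut back to the chalcone A3, which comes from a Claisen–Schmidt condensation of the acetophenone A1 with the aldehyde A2.
- Forward key step: Algar–Flynn–Oyamada oxidative cyclisation (H2O2, NaOH), then hydrogenolysis.
- Grounds for preferring the chosen plan:
  - The whole difficulty of ring A passes unchanged into A1, a hexasubstituted benzene whose preparation needs successive ring oxidations and selective alkylations. It should cost about as many steps as the entire chosen route.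
  - The substituent on the carbon of A3 that becomes C5 twists the aryl ketone out of conjugation. Mechanistically this favours five-membered closure at the alpha carbon over the six-membered closure that is wanted.
  - Alkaline peroxide is a poor medium for two very electron-rich rings.

**Alternative 2:**
- Cut: ring C is closed at a carbon–carbon bond, C4–C4a.
- Forward key step: intramolecular Friedel–Crafts acylation (Eaton's reagent) of the acrylic acid A5, made from the phenol A4 by addition–elimination to a beta-halo acrylate.
- Grounds for preferring the chosen plan: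
  - The closure is positionally clean, because A4 has one free ring position, but A4 is again a pentaoxygenated benzene, so the gain in simplicity is small.
  - A5 is a tetrasubstituted enol ether that must hold the (E) geometry, with the acid cis to the aryloxy group.
  - The strongly acidic dehydrating medium endangers benzyl ethers and the methoxy group next to the reacting carbon.

**Alternative 3:**
- Cut: the C6–O and C8–O bonds are cut, so that ring A is oxygenated late.
- Forward key step: the 5,7-dihydroxyflavonol ether A6 is brominated to the 6,8-dibromide A7, followed by double copper-mediated methoxylation (CuBr, NaOMe, DMF) and methylation of O7.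
- Grounds for preferring the chosen plan:
  - A6 must first be built by the conventional route, and three or four steps follow it, so the sequence is longer.
  - Both C–O couplings occur at carbons flanked by two oxygens, where substitution is slow and loss of bromine by protonation is the expected competitor.
  - Ring B, an activated 1,4-dialkoxybenzene, competes for bromine, and hot methoxide can open ring C.

Key step: step 7

Assumption: 1, 4 and 9 are taken as commercial. Compounds 11, 12, 13 and 15 each hold one stereocentre that is carried as the racemate, since it vanishes when ring A becomes aromatic.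

## Steps

Step 1
Reactants: 1 3-hydroxy-4H-pyran-4-one (pyromeconic acid)
Product: 2 2-bromo-3-hydroxy-4H-pyran-4-one
Conditions: NBS (1.0 equiv), MeCN, 0 °C to rt
Reagents that add atoms: N-bromosuccinimide (NBS), O=C1CCC(=O)N1Br
Why: Electrophilic halogenation of an enol: the C3 hydroxyl makes C2 the nucleophilic enol carbon, the position at which 3-hydroxy-4-pyranones undergo aldol, Mannich and halogenation reactions. One equivalent of NBS at low temperature limits a second bromination at C5.

Step 2
Reactants: 2 2-bromo-3-hydroxy-4H-pyran-4-one
Product: 3 2-bromo-3-(methoxymethoxy)-4H-pyran-4-one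
Conditions: MOMCl, iPr2NEt, CH2Cl2, 0 °C to rt
Reagents that add atoms: chloromethyl methyl ether (MOMCl), COCCl
Why: O-Alkylation of an acidic enol with MOMCl and a hindered amine. The acetal masks the chelating diosphenol against zinc, lithium and silver reagents and is stable to base and heat.

Step 3
Reactants: 4 hydroquinone (benzene-1,4-diol)
Product: 5 1,4-bis(methoxymethoxy)benzene
Conditions: NaH, MOMCl, DMF, 0 °C to rt
Reagents that add atoms: chloromethyl methyl ether (MOMCl), COCCl
Why: Williamson-type double O-alkylation of the bis-phenoxide. The two acetal groups protect the hydroquinone from oxidation and act as directing groups in step 4.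

Step 4
Reactants: 5 1,4-bis(methoxymethoxy)benzene; 3 2-bromo-3-(methoxymethoxy)-4H-pyran-4-one
Product: 8 2-[2,5-bis(methoxymethoxy)phenyl]-3-(methoxymethoxy)-4H-pyran-4-one, via aryllithium 6 (not isolated), via arylzinc chloride 7 (not isolated)
Conditions: n-BuLi, THF, 0 °C to rt; ZnCl2, THF, 0 °C; then 3, Pd(OAc)2 (2 mol %), SPhos (4 mol %), THF, 50 °C
Reagents that add atoms: none
Why: Directed ortho-lithiation (the four ring hydrogens of 5 are equivalent, each ortho to an acetal oxygen), transmetalation to zinc and Negishi cross-coupling. The C2–Br bond of 3 is a vinylogous acyl bromide that adds readily to zerovalent palladium, the arylzinc is too soft to attack C4=O, and the bulky biarylphosphine helps reductive elimination between two ortho-oxygenated carbons.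

Step 5
Reactants: 8 2-[2,5-bis(methoxymethoxy)phenyl]-3-(methoxymethoxy)-4H-pyran-4-one; 9 dimethyl squarate (3,4-dimethoxycyclobut-3-ene-1,2-dione)
Product: 12 4-hydroxy-2,3-dimethoxy-4-{6-[2,5-bis(methoxymethoxy)phenyl]-5-(methoxymethoxy)-4-oxo-4H-pyran-2-yl}cyclobut-2-en-1-one (racemic), via 6-lithiopyranone 10 (not isolated), via lithium alkoxide 11 (not isolated)
Conditions: TMPH, n-BuLi, THF, −78 to 0 °C (gives LiTMP); 8, THF, −78 °C; cannulated into 9 (1.5 equiv), THF, −78 °C; aq. NH4Cl
Reagents that add atoms: none
Why: Deprotonative lithiation next to the ring oxygen with a hindered lithium amide, as known for C2 of chromones and C6 of 4-pyranones, followed by 1,2-addition of the heteroaryllithium to a squarate carbonyl, the standard entry to 4-substituted 4-hydroxycyclobutenones. C2 is blocked by ring B, the C6–H is the most acidic sp2 hydrogen (inductive pull of O1, beta position of the enone), and LiTMP at −78 °C is too weak a base to ortho-lithiate ring B. The two carbonyl groups of 9 are equivalent, inverse addition prevents a second addition, and the new quaternary stereocentre forms as a racemate that is erased in step 7.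

Step 6
Reactants: 12 4-hydroxy-2,3-dimethoxy-4-{6-[2,5-bis(methoxymethoxy)phenyl]-5-(methoxymethoxy)-4-oxo-4H-pyran-2-yl}cyclobut-2-en-1-one
Product: 13 2,3,4-trimethoxy-4-{6-[2,5-bis(methoxymethoxy)phenyl]-5-(methoxymethoxy)-4-oxo-4H-pyran-2-yl}cyclobut-2-en-1-one (racemic)
Conditions: MeI (excess), Ag2O, MeCN, rt, dark
Reagents that add atoms: iodomethane (MeI), CI
Why: Purdie methylation (Ag2O, MeI) is the usual near-neutral way to cap the tertiary carbinol of squarate adducts. It avoids a free alkoxide that could revert by loss of the stabilised pyranonyl anion, and MeI is too weak an alkylating agent to turn the ring C carbonyl oxygen into a pyrylium salt.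

Step 7
Reactants: 13 2,3,4-trimethoxy-4-{6-[2,5-bis(methoxymethoxy)phenyl]-5-(methoxymethoxy)-4-oxo-4H-pyran-2-yl}cyclobut-2-en-1-one
Product: 16 5-hydroxy-6,7,8-trimethoxy-3-(methoxymethoxy)-2-[2,5-bis(methoxymethoxy)phenyl]-4H-chromen-4-one, via (Z)-dienylketene 14 (not isolated), via 4aH-chromene-4,5-dione 15 (not isolated)
Conditions: p-xylene (0.01 M, degassed), 138 °C, Ar
Reagents that add atoms: none
Why: Heat opens the four-membered ring of 13 by conrotatory 4π electrocyclic cleavage of the bond between its carbonyl carbon (future C5) and its quaternary carbon (future C8); torquoselectivity sends the donor OMe on that carbon outward and the pyranonyl group inward, which gives the (Z)-dienylketene 14 with the ketene next to the pyranone C–H. Ring A is then closed by a thermal disrotatory 6π electrocyclisation of 14 (ketene C=C, central C=C, pyranone C5=C6), which forms the C4a–C5 bond and the six-membered carbocycle of 15. In 15 the C4a hydrogen lies between the C4 and C5 carbonyl groups and should shift at once to O5, so the only new stereocentre (C4a, uncontrolled, racemic) is erased, and aromatisation plus the O5–H···O=C4 hydrogen bond make the sequence irreversible. The closest known reaction type is the Moore rearrangement, the thermal ring expansion of squarate-derived 4-aryl-, 4-heteroaryl- and 4-alkenyl-4-alkoxycyclobutenones to monoprotected hydroquinones. Positional selectivity is secured by the substrate: the ring C carbon that carries the four-membered ring has O1 as one neighbour and the C–H carbon as the other, so only one closure exists. That C–H carbon is the nucleophilic alpha carbon of a vinylogous ester and matches the electrophilic ketene carbon, and a 4-pyranone gives up far less aromatic stabilisation in 15 than the benzene rings that undergo the same reaction. The differentiation of the oxygens follows from the mechanism: the ketene oxygen becomes the only free hydroxyl (O5), the ether oxygen set in step 6 becomes O8, and the two enol ether groups become O6 and O7. Ring opening is reversible, so a ketene of the wrong geometry returns to 13, and dilution with exclusion of air and water keeps 14 from dimerising or being trapped.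

Step 8
Reactants: 16 5-hydroxy-6,7,8-trimethoxy-3-(methoxymethoxy)-2-[2,5-bis(methoxymethoxy)phenyl]-4H-chromen-4-one
Product: 17 3,5-dihydroxy-2-(2,5-dihydroxyphenyl)-6,7,8-trimethoxy-4H-chromen-4-one (target)
Conditions: 3 M aq. HCl, THF, 50 °C, Ar
Reagents that add atoms: none
Why: Acid hydrolysis of three methoxymethyl acetals, to which aryl methyl ethers are inert. The acidic, oxygen-free medium keeps ring B in the hydroquinone state, and an opening and reclosure of ring C would be degenerate because of the symmetry of ring A.

## Compound list

1 | 3-hydroxy-4H-pyran-4-one (pyromeconic acid) | O=c1ccocc1O | starting material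
2 | 2-bromo-3-hydroxy-4H-pyran-4-one | O=c1ccoc(Br)c1O | intermediate
3 | 2-bromo-3-(methoxymethoxy)-4H-pyran-4-one | O=c1ccoc(Br)c1OCOC | intermediate
4 | hydroquinone | Oc1ccc(O)cc1 | starting material
5 | 1,4-bis(methoxymethoxy)benzene | COCOc1ccc(OCOC)cc1 | intermediate
6 | [2,5-bis(methoxymethoxy)phenyl]lithium (not isolated) | [Li]c1cc(OCOC)ccc1OCOC | intermediate
7 | [2,5-bis(methoxymethoxy)phenyl]zinc chloride (not isolated) | Cl[Zn]c1cc(OCOC)ccc1OCOC | intermediate
8 | 2-[2,5-bis(methoxymethoxy)phenyl]-3-(methoxymethoxy)-4H-pyran-4-one | O=c1ccoc(-c2cc(OCOC)ccc2OCOC)c1OCOC | intermediate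
9 | dimethyl squarate (3,4-dimethoxycyclobut-3-ene-1,2-dione) | COC1=C(OC)C(=O)C1=O | starting material
10 | {6-[2,5-bis(methoxymethoxy)phenyl]-5-(methoxymethoxy)-4-oxo-4H-pyran-2-yl}lithium (not isolated) | [Li]c1cc(=O)c(OCOC)c(-c2cc(OCOC)ccc2OCOC)o1 | intermediate
11 | lithium alkoxide of 12, racemic (not isolated) | [Li]OC1(c2cc(=O)c(OCOC)c(-c3cc(OCOC)ccc3OCOC)o2)C(OC)=C(OC)C1=O | intermediate
12 | 4-hydroxy-2,3-dimethoxy-4-{6-[2,5-bis(methoxymethoxy)phenyl]-5-(methoxymethoxy)-4-oxo-4H-pyran-2-yl}cyclobut-2-en-1-one, racemic | OC1(c2cc(=O)c(OCOC)c(-c3cc(OCOC)ccc3OCOC)o2)C(OC)=C(OC)C1=O | intermediate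
13 | 2,3,4-trimethoxy-4-{6-[2,5-bis(methoxymethoxy)phenyl]-5-(methoxymethoxy)-4-oxo-4H-pyran-2-yl}cyclobut-2-en-1-one, racemic | COC1(c2cc(=O)c(OCOC)c(-c3cc(OCOC)ccc3OCOC)o2)C(OC)=C(OC)C1=O | intermediate
14 | (Z)-2,3,4-trimethoxy-4-{6-[2,5-bis(methoxymethoxy)phenyl]-5-(methoxymethoxy)-4-oxo-4H-pyran-2-yl}buta-1,3-dien-1-one (not isolated) | O=C=C(OC)/C(OC)=C(\c1cc(=O)c(OCOC)c(-c2cc(OCOC)ccc2OCOC)o1)OC | intermediate
15 | 6,7,8-trimethoxy-3-(methoxymethoxy)-2-[2,5-bis(methoxymethoxy)phenyl]-4aH-chromene-4,5-dione, racemic (not isolated) | COC1=C(OC)C(=O)C2C(=O)C(OCOC)=C(c3cc(OCOC)ccc3OCOC)OC2=C1OC | intermediate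
16 | 5-hydroxy-6,7,8-trimethoxy-3-(methoxymethoxy)-2-[2,5-bis(methoxymethoxy)phenyl]-4H-chromen-4-one | COCOc1ccc(OCOC)c(-c2oc3c(OC)c(OC)c(OC)c(O)c3c(=O)c2OCOC)c1 | intermediate
17 | 3,5-dihydroxy-2-(2,5-dihydroxyphenyl)-6,7,8-trimethoxy-4H-chromen-4-one | COc1c(OC)c(O)c2c(=O)c(O)c(-c3cc(O)ccc3O)oc2c1OC | target

## Step count and least certain steps

Total step count: 8. Longest linear sequence: 7 steps (steps 1, 2, 4, 5, 6, 7 and 8, from 1). Step 3 lies on the shorter branch from 4.

**Step 7 (key step).**
- Most likely failure: slow 6π closure onto the cross-conjugated double bond of ring C. The reversibly formed ketene would then be drained by dimerisation, by capture with traces of water, or by slow thermal loss of acetal groups during long heating.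
- Fallback (sets out from 9, comes back at 17): the same ring expansion is run on the most electron-rich and least hindered partner, and ring C is closed afterwards in the classical sense.
  - Methyl vinyl ether is lithiated (t-BuLi, THF) to 1-methoxyethenyllithium F1. This is added to 9 and the adduct is O-methylated (MeOTf) to give 2,3,4-trimethoxy-4-(1-methoxyethenyl)cyclobut-2-en-1-one F2.
  - Heating in toluene should give 2,3,4,5-tetramethoxyphenol F3.
  - Friedel–Crafts acylation at its only free position (methoxyacetyl chloride, BF3·OEt2) gives 1-(2-hydroxy-3,4,5,6-tetramethoxyphenyl)-2-methoxyethan-1-one F4.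
  - Allan–Robinson condensation of F4 with 2,5-bis(benzyloxy)benzoic anhydride F5 (from the purchased acid and DCC; Et3N, 160 °C) gives 2-[2,5-bis(benzyloxy)phenyl]-3,5,6,7,8-pentamethoxy-4H-chromen-4-one F6.
  - Chelation-directed dealkylation (AlBr3, MeCN) should remove the two methyl ethers beside C4=O (O3, O5) together with the two benzyl ethers and give 17.
  - This retreat gives up the mechanistic differentiation of O5 and rests on selective dealkylation instead.

**Step 5.**
- Most likely failures: metalation at the wrong carbon (the C–H beside C4=O, followed by beta-elimination of O1 and ring opening), self-condensation of the lithiated ring with unmetalated 8, or sluggish addition of this stabilised carbanion.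
- Fallback (sets out from 8, comes back at 12): C–H metalation and C–C bond formation are separated by an isolable halide.
  - A Lewis-acid-free zinc amide (TMPZnCl·LiCl, THF, rt) should take the most acidic hydrogen and give the C6-zincated pyranone F7, which does not self-condense.
  - Iodine converts F7 into the 6-iodopyranone F8, whose constitution can be settled at a stable stage.
  - Iodine–magnesium exchange (iPrMgCl·LiCl, THF, −78 to −40 °C) gives the C6-magnesiated pyranone F9 without any amine present. F9 is added to 9 and quenched to give 12.

**Step 6.**
- Most likely failures: reversal of the addition through transient alkoxide, very slow alkylation of the hindered tertiary carbinol, or alkylation at the ring C carbonyl oxygen.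
- Fallback (sets out from 12, comes back at 16): the order of ring expansion and methylation is inverted, and the selection between O5 and O8 is left to hydrogen bonding.
  - Heating 12 in degassed toluene or xylene should give 5,8-dihydroxy-6,7-dimethoxy-3-(methoxymethoxy)-2-[2,5-bis(methoxymethoxy)phenyl]-4H-chromen-4-one F10. It is handled under argon, and Na2S2O4 is used if air oxidation sets in.
  - One equivalent of Me2SO4 with K2CO3 in acetone should methylate O8 only, because O5–H is chelated to C4=O. This gives 16.

**Step 4.**
- Most likely failures: slow transmetalation and reductive elimination between two ortho-oxygenated carbons, which leaves room for protonation and homocoupling of the arylzinc, or attack of residual aryllithium on ring C.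
- Fallback (sets out from 1 and 5, comes back at 8): the polarity of the coupling is reversed and the bromination is dropped.
  - 1 is protected (MOMCl, iPr2NEt) as 3-(methoxymethoxy)-4H-pyran-4-one F11.
  - 5 is lithiated to 6 and quenched with iodine to give 2-iodo-1,4-bis(methoxymethoxy)benzene F12.
  - F11 is zincated at C2–H, which is flanked by O1 and the acetal oxygen (TMPZnCl·LiCl), to give the pyranon-2-ylzinc chloride F13.
  - F13 is coupled with F12 (Pd(OAc)2, SPhos) to give 8.

## Further compounds

F1 | step 7 | 1-methoxyethenyllithium | [Li]C(=C)OC
F2 | step 7 | 2,3,4-trimethoxy-4-(1-methoxyethenyl)cyclobut-2-en-1-one (racemic) | COC(=C)C1(OC)C(OC)=C(OC)C1=O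
F3 | step 7 | 2,3,4,5-tetramethoxyphenol | COc1cc(O)c(OC)c(OC)c1OC
F4 | step 7 | 1-(2-hydroxy-3,4,5,6-tetramethoxyphenyl)-2-methoxyethan-1-one | COCC(=O)c1c(O)c(OC)c(OC)c(OC)c1OC
F5 | step 7 | 2,5-bis(benzyloxy)benzoic anhydride | O=C(OC(=O)c1cc(OCc2ccccc2)ccc1OCc1ccccc1)c1cc(OCc2ccccc2)ccc1OCc1ccccc1
F6 | step 7 | 2-[2,5-bis(benzyloxy)phenyl]-3,5,6,7,8-pentamethoxy-4H-chromen-4-one | COc1c(OC)c(OC)c2c(=O)c(OC)c(-c3cc(OCc4ccccc4)ccc3OCc3ccccc3)oc2c1OC
F7 | step 5 | chloro{6-[2,5-bis(methoxymethoxy)phenyl]-5-(methoxymethoxy)-4-oxo-4H-pyran-2-yl}zinc | Cl[Zn]c1cc(=O)c(OCOC)c(-c2cc(OCOC)ccc2OCOC)o1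
F8 | step 5 | 2-[2,5-bis(methoxymethoxy)phenyl]-6-iodo-3-(methoxymethoxy)-4H-pyran-4-one | Ic1cc(=O)c(OCOC)c(-c2cc(OCOC)ccc2OCOC)o1
F9 | step 5 | chloro{6-[2,5-bis(methoxymethoxy)phenyl]-5-(methoxymethoxy)-4-oxo-4H-pyran-2-yl}magnesium | Cl[Mg]c1cc(=O)c(OCOC)c(-c2cc(OCOC)ccc2OCOC)o1
F10 | step 6 | 5,8-dihydroxy-6,7-dimethoxy-3-(methoxymethoxy)-2-[2,5-bis(methoxymethoxy)phenyl]-4H-chromen-4-one | COCOc1ccc(OCOC)c(-c2oc3c(O)c(OC)c(OC)c(O)c3c(=O)c2OCOC)c1
F11 | step 4 | 3-(methoxymethoxy)-4H-pyran-4-one | O=c1ccocc1OCOC
F12 | step 4 | 2-iodo-1,4-bis(methoxymethoxy)benzene | COCOc1ccc(OCOC)c(I)c1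
F13 | step 4 | chloro[3-(methoxymethoxy)-4-oxo-4H-pyran-2-yl]zinc | Cl[Zn]c1occc(=O)c1OCOC
A1 | alternative 1 | 1-[2-(benzyloxy)-6-hydroxy-3,4,5-trimethoxyphenyl]ethan-1-one | CC(=O)c1c(O)c(OC)c(OC)c(OC)c1OCc1ccccc1
A2 | alternative 1 | 2,5-bis(benzyloxy)benzaldehyde | O=Cc1cc(OCc2ccccc2)ccc1OCc1ccccc1
A3 | alternative 1 | (E)-1-[2-(benzyloxy)-6-hydroxy-3,4,5-trimethoxyphenyl]-3-[2,5-bis(benzyloxy)phenyl]prop-2-en-1-one | O=C(/C=C/c1cc(OCc2ccccc2)ccc1OCc1ccccc1)c1c(O)c(OC)c(OC)c(OC)c1OCc1ccccc1
A4 | alternative 2 | 5-(benzyloxy)-2,3,4-trimethoxyphenol | COc1c(O)cc(OCc2ccccc2)c(OC)c1OC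
A5 | alternative 2 | (E)-2-(benzyloxy)-3-[5-(benzyloxy)-2,3,4-trimethoxyphenoxy]-3-[2,5-bis(benzyloxy)phenyl]prop-2-enoic acid | OC(=O)/C(OCc1ccccc1)=C(\Oc1cc(OCc2ccccc2)c(OC)c(OC)c1OC)c1cc(OCc2ccccc2)ccc1OCc1ccccc1
A6 | alternative 3 | 3-(benzyloxy)-2-[2,5-bis(benzyloxy)phenyl]-5,7-dihydroxy-4H-chromen-4-one | O=c1c(OCc2ccccc2)c(-c2cc(OCc3ccccc3)ccc2OCc2ccccc2)oc2cc(O)cc(O)c12
A7 | alternative 3 | 3-(benzyloxy)-2-[2,5-bis(benzyloxy)phenyl]-6,8-dibromo-5,7-dihydroxy-4H-chromen-4-one | O=c1c(OCc2ccccc2)c(-c2cc(OCc3ccccc3)ccc2OCc2ccccc2)oc2c(Br)c(O)c(Br)c(O)c12
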